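**Strategy.** Everything rests on cutting the C8 side chain of ring A on both sides of its only stereocentre, at C8–C1'' and C2''–C3''. Because C2'' lies between the benzylic C1'' methylene and the C3'' methylene, C1''–C2'' can be supplied as a vinyl boronate that accepts an aryl group at one carbon and an alkyl group at the other. A single palladium-catalysed conjunctive coupling thus joins ring A, the two-carbon unit and the oxygenated chain, sets C2'' under ligand control and leaves boron there for stereoretentive isopropenylation. Its precursors are a symmetrical 2,6-bis(MOM-oxy)-4-methoxyphenyl triflate and a lithium vinyl(alkyl)boronate made in the flask. Ring C is closed afterwards from a ring A ynone.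

Key step: step 6

Remarks on the chemistry:
- Side-chain atoms are numbered C1'' (CH2 on C8), C2'' (stereocentre), C3'', C4'', C5'' (carbinol carbon).
- L* is one antipode of 1,1′-bis[bis(3,5-dimethylphenyl)phosphino]-2,2′-bis[α-(dimethylamino)benzyl]ferrocene (MandyPhos type). Assumption: the antipode that delivers (R)-13 is assigned in a pilot run by oxidising 13 to the carbinol and Mosher analysis; the mirror-image ligand is used if the sense is opposite.
- The alkyllithium is made by lithium–iodine exchange, so the boronate carries LiI. CF3SO3K is added in step 6 to take up this iodide, which would otherwise occupy the palladium site needed by the alkene.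
- The final unmasking avoids Brønsted acid, because the isopropenyl group and the tertiary carbinol would add solvent or cyclise onto the C7 phenol under acid.

**Step 1**
Reactants: 1 5-methoxyresorcinol
Product: 2 1-methoxy-3,5-bis(methoxymethoxy)benzene
Conditions: MOMCl, iPr2NEt, CH2Cl2, 0 °C → rt
Reagents that add atoms: chloromethyl methyl ether, COCCl
Why: O-alkylation of both phenols with MOMCl under amine base is routine and installs the acetal ethers that direct both later ring metalations.

**Step 2**
Reactants: 2 1-methoxy-3,5-bis(methoxymethoxy)benzene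
Product: 5 4-methoxy-2,6-bis(methoxymethoxy)phenol, via aryllithium 3 (not isolated), via lithium aryltrimethoxyborate 4 (not isolated)
Conditions: n-BuLi, THF, 0 °C → rt; B(OMe)3, −78 °C → rt; 30% aq H2O2, 0 °C → rt
Reagents that add atoms: hydrogen peroxide, OO
Why: Directed ortho-metalation is expected at the C–H flanked by the two MOM ethers (MOM-oxy outranks methoxy as a directing group and the site is doubly chelated), and borylation followed by peroxide-induced 1,2-aryl shift turns the C–Li bond into the phenol.

**Step 3**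
Reactants: 5 4-methoxy-2,6-bis(methoxymethoxy)phenol
Product: 6 4-methoxy-2,6-bis(methoxymethoxy)phenyl trifluoromethanesulfonate
Conditions: Tf2O, pyridine, CH2Cl2, 0 °C
Reagents that add atoms: trifluoromethanesulfonic anhydride, O=S(=O)(OS(=O)(=O)C(F)(F)F)C(F)(F)F
Why: O-sulfonylation of the phenol with Tf2O is reliable even for a 2,6-disubstituted phenol, and pyridine buffers the acid so the MOM acetals survive.

**Step 4**
Reactants: 7 3-methylbutane-1,3-diol
Product: 8 4-iodo-2-methylbutan-2-ol
Conditions: I2, PPh3, imidazole, CH2Cl2, 0 °C → rt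
Reagents that add atoms: iodine, II
Why: The Appel reaction is selective for the primary hydroxyl because the tertiary carbinol cannot be displaced by SN2 at the alkoxyphosphonium stage.

**Step 5**
Reactants: 8 4-iodo-2-methylbutan-2-ol
Product: 9 triethyl[(4-iodo-2-methylbutan-2-yl)oxy]silane
Conditions: TESOTf, 2,6-lutidine, CH2Cl2, −78 → 0 °C
Reagents that add atoms: triethylsilyl trifluoromethanesulfonate, CC[Si](CC)(CC)OS(=O)(=O)C(F)(F)F
Why: A silyl triflate with 2,6-lutidine silylates even a tertiary alcohol at low temperature, and the primary iodide is inert to these conditions.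

**Step 6**
Reactants: 9 triethyl[(4-iodo-2-methylbutan-2-yl)oxy]silane; 10 vinylboronic acid pinacol ester; 6 4-methoxy-2,6-bis(methoxymethoxy)phenyl trifluoromethanesulfonate
Product: 13 2-[(2R)-1-[4-methoxy-2,6-bis(methoxymethoxy)phenyl]-5-methyl-5-(triethylsilyloxy)hexan-2-yl]-4,4,5,5-tetramethyl-1,3,2-dioxaborolane, via alkyllithium 11 (not isolated), via lithium vinylboronate complex 12 (not isolated)
Conditions: 9, t-BuLi (2.0 equiv), Et2O–pentane, −78 °C; 10, −78 → 0 °C; swap to THF; 6, Pd(OAc)2 (3 mol %), L* (3.6 mol %), CF3SO3K, 60 °C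
Reagents that add atoms: none
Why: Triflate 6 adds oxidatively to zerovalent palladium, and because triflate does not stay on the metal the arylpalladium cation (divalent palladium) can take up the alkene of ate complex 12; the silyloxyalkyl group then moves from boron to the α-carbon on the face opposite the metal while the terminal carbon binds palladium, and reductive elimination joins C8 to C1''. The closest known reaction type is the enantioselective palladium-catalysed conjunctive cross-coupling of vinylboron ate complexes with aryl triflates. No ring is closed. The C2'' stereocentre has no substrate control and is set by the chiral ferrocenyl diphosphine, which distinguishes the two faces of the bound vinyl group during the 1,2-shift. The step needs the conjunctive path to win over direct Suzuki-type transfer of vinyl or alkyl and over β-hydride loss; the unsubstituted vinyl terminus, the readily migrating primary alkyl group, the wide-bite-angle ligand and removal of iodide by CF3SO3K should secure this. The two ortho MOM ethers of 6 are identical, so no regiochemical question arises on ring A, and exactly two equivalents of t-BuLi keep a tert-butyl boronate from forming.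

**Step 7**
Reactants: 14 2-bromopropene; 13 the (R)-boronic ester
Product: 18 5-methoxy-1,3-bis(methoxymethoxy)-2-[(2R)-5-methyl-2-(prop-1-en-2-yl)-5-(triethylsilyloxy)hexyl]benzene, via isopropenyllithium 15 (not isolated), via lithium isopropenylboronate complex 16 (not isolated), via iodoalkyl boronic ester 17 (not isolated)
Conditions: 14, t-BuLi (2 equiv), THF, −78 °C; 13, −78 °C; I2, MeOH, −78 °C; NaOMe, MeOH, −78 °C → rt
Reagents that add atoms: none
Why: Zweifel olefination: isopropenyllithium adds to boron, iodine activates the alkene so that the secondary alkyl group migrates with retention at C2'', and methoxide triggers anti elimination of boron and iodide; the alkene is 1,1-disubstituted, so no alkene geometry is at stake.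

**Step 8**
Reactants: 19 2,4-dihydroxybenzaldehyde
Product: 20 2,4-bis(methoxymethoxy)benzaldehyde
Conditions: MOMCl, iPr2NEt, CH2Cl2, 0 °C → reflux
Reagents that add atoms: chloromethyl methyl ether, COCCl
Why: O-alkylation with excess MOMCl and gentle heating also protects the hydrogen-bonded ortho phenol.

**Step 9**
Reactants: 20 2,4-bis(methoxymethoxy)benzaldehyde
Product: 21 1-ethynyl-2,4-bis(methoxymethoxy)benzene
Conditions: dimethyl (1-diazo-2-oxopropyl)phosphonate, K2CO3, MeOH, rt
Reagents that add atoms: dimethyl (1-diazo-2-oxopropyl)phosphonate, COP(=O)(OC)C(=[N+]=[N-])C(C)=O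
Why: Seyferth–Gilbert homologation in its Ohira–Bestmann form converts aryl aldehydes into terminal alkynes under mild carbonate conditions that leave the acetals untouched.

**Step 10**
Reactants: 21 1-ethynyl-2,4-bis(methoxymethoxy)benzene
Product: 24 3-[2,4-bis(methoxymethoxy)phenyl]prop-2-ynal, via lithium acetylide 22 (not isolated), via lithium hemiaminal alkoxide 23 (not isolated)
Conditions: n-BuLi, THF, −78 °C; DMF, −78 → 0 °C; poured into cold aq KH2PO4
Reagents that add atoms: N,N-dimethylformamide, CN(C)C=O
Why: Formylation of a lithium acetylide with DMF is standard, and the inverse buffered quench releases the ynal while keeping the liberated dimethylamine protonated so that it cannot add to the triple bond.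

**Step 11**
Reactants: 18 the isopropenyl arene; 24 3-[2,4-bis(methoxymethoxy)phenyl]prop-2-ynal
Product: 26 1-{6-methoxy-2,4-bis(methoxymethoxy)-3-[(2R)-5-methyl-2-(prop-1-en-2-yl)-5-(triethylsilyloxy)hexyl]phenyl}-3-[2,4-bis(methoxymethoxy)phenyl]prop-2-yn-1-ol (both carbinol epimers), via aryllithium 25 (not isolated)
Conditions: 18, n-BuLi, THF, 0 °C; 24, −78 °C; aq NH4Cl
Reagents that add atoms: none
Why: Directed ortho-metalation occurs at the only ring hydrogens, which are equivalent and flanked by MOM-oxy and methoxy, and the aryllithium adds 1,2 to the ynal at low temperature; the carbinol centre forms without control and is removed in step 12.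

**Step 12**
Reactants: 26 the propargylic alcohol
Product: 27 1-{6-methoxy-2,4-bis(methoxymethoxy)-3-[(2R)-5-methyl-2-(prop-1-en-2-yl)-5-(triethylsilyloxy)hexyl]phenyl}-3-[2,4-bis(methoxymethoxy)phenyl]prop-2-yn-1-one
Conditions: MnO2 (activated, excess), CH2Cl2, rt
Reagents that add atoms: none
Why: MnO2 oxidises the doubly activated (benzylic and propargylic) alcohol selectively under neutral conditions that leave the alkene, the acetals and the silyl ether alone.

**Step 13**
Reactants: 27 the ynone
Product: 30 2-(2,4-dihydroxyphenyl)-7-hydroxy-5-methoxy-8-[(2R)-5-methyl-2-(prop-1-en-2-yl)-5-(triethylsilyloxy)hexyl]-4H-chromen-4-one, via tetrakis(trimethylsilyl) aryl ether 28 (not isolated), via diethylamino enone 29 (not isolated)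
Conditions: TMSOTf, 2,2′-bipyridyl, CH3CN, 0 °C → rt; then MeOH, Et2NH, rt → 40 °C
Reagents that add atoms: none
Why: Silyl triflate buffered by 2,2′-bipyridyl exchanges aryl MOM ethers for aryl silyl ethers without free Brønsted acid, methanolic diethylamine then frees the phenols and adds to the ynone, and the ortho phenol closes ring C by 6-endo addition–elimination at the enaminone carbon, which excludes the 5-exo (aurone) mode.

**Step 14**
Reactants: 30 the silyl-protected flavone
Product: 31 2-(2,4-dihydroxyphenyl)-7-hydroxy-8-[(2R)-5-hydroxy-5-methyl-2-(prop-1-en-2-yl)hexyl]-5-methoxy-4H-chromen-4-one (CNP0256984.1)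
Conditions: TBAF, THF, 0 °C → rt; aq NH4Cl
Reagents that add atoms: none
Why: Fluoride cleaves the tertiary triethylsilyl ether under non-acidic conditions, so neither the isopropenyl group nor the tertiary carbinol can ionise and C2'' is untouched.

**Compound list**

1 | 5-methoxyresorcinol (5-methoxybenzene-1,3-diol) | COc1cc(O)cc(O)c1 | starting material
2 | 1-methoxy-3,5-bis(methoxymethoxy)benzene | COCOc1cc(OC)cc(OCOC)c1 | intermediate
3 | [4-methoxy-2,6-bis(methoxymethoxy)phenyl]lithium (not isolated) | [Li]c1c(OCOC)cc(OC)cc1OCOC | intermediate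
4 | lithium trimethoxy[4-methoxy-2,6-bis(methoxymethoxy)phenyl]borate (not isolated) | [Li+].CO[B-](OC)(OC)c1c(OCOC)cc(OC)cc1OCOC | intermediate
5 | 4-methoxy-2,6-bis(methoxymethoxy)phenol | COCOc1cc(OC)cc(OCOC)c1O | intermediate
6 | 4-methoxy-2,6-bis(methoxymethoxy)phenyl trifluoromethanesulfonate | COCOc1cc(OC)cc(OCOC)c1OS(=O)(=O)C(F)(F)F | intermediate
7 | 3-methylbutane-1,3-diol | CC(C)(O)CCO | starting material
8 | 4-iodo-2-methylbutan-2-ol | CC(C)(O)CCI | intermediate
9 | triethyl[(4-iodo-2-methylbutan-2-yl)oxy]silane | CC[Si](CC)(CC)OC(C)(C)CCI | intermediate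
10 | vinylboronic acid pinacol ester (4,4,5,5-tetramethyl-2-vinyl-1,3,2-dioxaborolane) | C=CB1OC(C)(C)C(C)(C)O1 | starting material
11 | [3-methyl-3-(triethylsilyloxy)butyl]lithium (not isolated) | [Li]CCC(C)(C)O[Si](CC)(CC)CC | intermediate
12 | lithium 4,4,5,5-tetramethyl-2-[3-methyl-3-(triethylsilyloxy)butyl]-2-vinyl-1,3,2-dioxaborolan-2-uide (not isolated) | [Li+].C=C[B-]1(CCC(C)(C)O[Si](CC)(CC)CC)OC(C)(C)C(C)(C)O1 | intermediate
13 | 2-[(2R)-1-[4-methoxy-2,6-bis(methoxymethoxy)phenyl]-5-methyl-5-(triethylsilyloxy)hexan-2-yl]-4,4,5,5-tetramethyl-1,3,2-dioxaborolane | CC1(C)OB(OC1(C)C)[C@H](CCC(C)(C)O[Si](CC)(CC)CC)Cc1c(OCOC)cc(OC)cc1OCOC | intermediate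
14 | 2-bromopropene | C=C(C)Br | starting material
15 | prop-1-en-2-yllithium (not isolated) | [Li]C(C)=C | intermediate
16 | lithium boronate complex of 13 carrying isopropenyl on boron, C2'' (R) as in 13 (not isolated) | [Li+].C=C(C)[B-]1(OC(C)(C)C(C)(C)O1)[C@H](CCC(C)(C)O[Si](CC)(CC)CC)Cc1c(OCOC)cc(OC)cc1OCOC | intermediate
17 | pinacol boronic ester with boron, CH3 and CH2I on the carbon attached to C2''; C2'' (R) by retention, new quaternary centre undefined (not isolated) | CC(CI)(B1OC(C)(C)C(C)(C)O1)[C@H](CCC(C)(C)O[Si](CC)(CC)CC)Cc1c(OCOC)cc(OC)cc1OCOC | intermediate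
18 | 5-methoxy-1,3-bis(methoxymethoxy)-2-[(2R)-5-methyl-2-(prop-1-en-2-yl)-5-(triethylsilyloxy)hexyl]benzene | C=C(C)[C@H](CCC(C)(C)O[Si](CC)(CC)CC)Cc1c(OCOC)cc(OC)cc1OCOC | intermediate
19 | 2,4-dihydroxybenzaldehyde | O=Cc1ccc(O)cc1O | starting material
20 | 2,4-bis(methoxymethoxy)benzaldehyde | COCOc1ccc(C=O)c(OCOC)c1 | intermediate
21 | 1-ethynyl-2,4-bis(methoxymethoxy)benzene | C#Cc1ccc(OCOC)cc1OCOC | intermediate
22 | lithium [2,4-bis(methoxymethoxy)phenyl]acetylide (not isolated) | [Li]C#Cc1ccc(OCOC)cc1OCOC | intermediate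
23 | lithium 1-(dimethylamino)-3-[2,4-bis(methoxymethoxy)phenyl]prop-2-yn-1-olate (not isolated) | [Li]OC(N(C)C)C#Cc1ccc(OCOC)cc1OCOC | intermediate
24 | 3-[2,4-bis(methoxymethoxy)phenyl]prop-2-ynal | O=CC#Cc1ccc(OCOC)cc1OCOC | intermediate
25 | {6-methoxy-2,4-bis(methoxymethoxy)-3-[(2R)-5-methyl-2-(prop-1-en-2-yl)-5-(triethylsilyloxy)hexyl]phenyl}lithium (not isolated) | C=C(C)[C@H](CCC(C)(C)O[Si](CC)(CC)CC)Cc1c(OCOC)cc(OC)c([Li])c1OCOC | intermediate
26 | 1-{6-methoxy-2,4-bis(methoxymethoxy)-3-[(2R)-5-methyl-2-(prop-1-en-2-yl)-5-(triethylsilyloxy)hexyl]phenyl}-3-[2,4-bis(methoxymethoxy)phenyl]prop-2-yn-1-ol, both carbinol epimers | C=C(C)[C@H](CCC(C)(C)O[Si](CC)(CC)CC)Cc1c(OCOC)cc(OC)c(C(O)C#Cc2ccc(OCOC)cc2OCOC)c1OCOC | intermediate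
27 | 1-{6-methoxy-2,4-bis(methoxymethoxy)-3-[(2R)-5-methyl-2-(prop-1-en-2-yl)-5-(triethylsilyloxy)hexyl]phenyl}-3-[2,4-bis(methoxymethoxy)phenyl]prop-2-yn-1-one | C=C(C)[C@H](CCC(C)(C)O[Si](CC)(CC)CC)Cc1c(OCOC)cc(OC)c(C(=O)C#Cc2ccc(OCOC)cc2OCOC)c1OCOC | intermediate
28 | 1-{6-methoxy-2,4-bis(trimethylsilyloxy)-3-[(2R)-5-methyl-2-(prop-1-en-2-yl)-5-(triethylsilyloxy)hexyl]phenyl}-3-[2,4-bis(trimethylsilyloxy)phenyl]prop-2-yn-1-one (not isolated) | C=C(C)[C@H](CCC(C)(C)O[Si](CC)(CC)CC)Cc1c(O[Si](C)(C)C)cc(OC)c(C(=O)C#Cc2ccc(O[Si](C)(C)C)cc2O[Si](C)(C)C)c1O[Si](C)(C)C | intermediate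
29 | 3-(diethylamino)-1-{2,4-dihydroxy-6-methoxy-3-[(2R)-5-methyl-2-(prop-1-en-2-yl)-5-(triethylsilyloxy)hexyl]phenyl}-3-(2,4-dihydroxyphenyl)prop-2-en-1-one, alkene geometry undefined (not isolated) | C=C(C)[C@H](CCC(C)(C)O[Si](CC)(CC)CC)Cc1c(O)cc(OC)c(C(=O)C=C(N(CC)CC)c2ccc(O)cc2O)c1O | intermediate
30 | 2-(2,4-dihydroxyphenyl)-7-hydroxy-5-methoxy-8-[(2R)-5-methyl-2-(prop-1-en-2-yl)-5-(triethylsilyloxy)hexyl]-4H-chromen-4-one | C=C(C)[C@H](CCC(C)(C)O[Si](CC)(CC)CC)Cc1c(O)cc(OC)c2c(=O)cc(-c3ccc(O)cc3O)oc12 | intermediate
31 | 2-(2,4-dihydroxyphenyl)-7-hydroxy-8-[(2R)-5-hydroxy-5-methyl-2-(prop-1-en-2-yl)hexyl]-5-methoxy-4H-chromen-4-one | C=C(C)[C@H](CCC(C)(C)O)Cc1c(O)cc(OC)c2c(=O)cc(-c3ccc(O)cc3O)oc12 | target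

**Count.** Total: 14 steps. Longest linear sequence: 9 steps (1, 2, 3, 6, 7, 11, 12, 13, 14). The chain branch (steps 4, 5) joins at step 6 and the ring B branch (steps 8–10) at step 11.

**Steps most likely to fail**

1. Step 6. Oxidative addition of the electron-rich, doubly ortho-substituted triflate may be slow. Residual iodide may block the cationic palladium site. Direct Suzuki-type transfer may compete with the boronate shift. Facial discrimination by the ligand may be insufficient.
Fallback by lithiation–borylation, setting out from 2 and returning at 13: aryllithium 3, made from 2 as in step 2, is added to 2-(iodomethyl)-4,4,5,5-tetramethyl-1,3,2-dioxaborolane. This should give the lithium aryl(iodomethyl)boronate complex F1, whose aryl group shifts to carbon with loss of iodide to give the benzylic boronic ester 2-[4-methoxy-2,6-bis(methoxymethoxy)benzyl]-4,4,5,5-tetramethyl-1,3,2-dioxaborolane F2. Separately, 4-methylpentane-1,4-diol (commercial, or from γ-butyrolactone and MeMgBr) is carbamoylated at the primary hydroxyl with N,N-diisopropylcarbamoyl chloride and Et3N to 4-hydroxy-4-methylpentyl N,N-diisopropylcarbamate F3. Silylation with TESOTf and 2,6-lutidine gives 4-methyl-4-(triethylsilyloxy)pentyl N,N-diisopropylcarbamate F4. Deprotonation with s-BuLi and (−)-sparteine in Et2O at −78 °C should give the configurationally stable (S)-1-lithio carbamate F5. This is borylated by F2 with retention to the lithium boronate complex F6. On warming with MgBr2·OEt2 the benzyl group migrates with inversion and expels the carbamate, which should give (R)-13. The route continues with step 7.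

2. Step 13. Exchange of four aryl MOM ethers may stall part-way. The silyl triflate and pyridine system may attack the ynone. Ring closure may lag behind phenol release.
Fallback, setting out from 27 and returning at 31: ynone 27 is first treated with Et2NH in EtOH at rt, which should give the fully protected 3-(diethylamino) enone F7 as an isolable compound. Short exposure of F7 to dilute HCl in MeOH–THF at 0 °C → rt then removes the four MOM acetals and the triethylsilyl ether, and the ortho phenol displaces the amine as soon as it is freed. This ends directly at 31 and replaces steps 13 and 14. The acid contact is kept short because the isopropenyl group can add methanol or the C7 phenol under prolonged acid.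

3. Step 2. Metalation may occur in part at the positions between methoxy and MOM-oxy, which would lead to the wrong phenol.
Fallback by halogen–lithium exchange on a regiodefined iodide, setting out from 1 and returning at 3: iodination of 1 with I2 and NaHCO3 in THF–water at 0 °C is expected to place iodine between the two hydroxyls and give 2-iodo-5-methoxybenzene-1,3-diol F8. MOMCl and iPr2NEt give 2-iodo-5-methoxy-1,3-bis(methoxymethoxy)benzene F9. n-BuLi in THF at −78 °C then generates aryllithium 3 with no positional ambiguity. Borylation and oxidation as in step 2 lead to 5.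

**Further compounds**

F1 | step 6 | lithium 2-(iodomethyl)-2-[4-methoxy-2,6-bis(methoxymethoxy)phenyl]-4,4,5,5-tetramethyl-1,3,2-dioxaborolan-2-uide | [Li+].COCOc1cc(OC)cc(OCOC)c1[B-]1(CI)OC(C)(C)C(C)(C)O1
F2 | step 6 | 2-[4-methoxy-2,6-bis(methoxymethoxy)benzyl]-4,4,5,5-tetramethyl-1,3,2-dioxaborolane | COCOc1cc(OC)cc(OCOC)c1CB1OC(C)(C)C(C)(C)O1
F3 | step 6 | 4-hydroxy-4-methylpentyl N,N-diisopropylcarbamate | CC(C)N(C(C)C)C(=O)OCCCC(C)(C)O
F4 | step 6 | 4-methyl-4-(triethylsilyloxy)pentyl N,N-diisopropylcarbamate | CC(C)N(C(C)C)C(=O)OCCCC(C)(C)O[Si](CC)(CC)CC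
F5 | step 6 | (S)-1-lithio-4-methyl-4-(triethylsilyloxy)pentyl N,N-diisopropylcarbamate | CC(C)N(C(C)C)C(=O)O[C@@H]([Li])CCC(C)(C)O[Si](CC)(CC)CC
F6 | step 6 | lithium boronate complex from F5 and F2 (boron in place of lithium with retention) | [Li+].CC(C)N(C(C)C)C(=O)O[C@@H]([B-]1(Cc2c(OCOC)cc(OC)cc2OCOC)OC(C)(C)C(C)(C)O1)CCC(C)(C)O[Si](CC)(CC)CC
F7 | step 13 | 3-(diethylamino)-1-{6-methoxy-2,4-bis(methoxymethoxy)-3-[(2R)-5-methyl-2-(prop-1-en-2-yl)-5-(triethylsilyloxy)hexyl]phenyl}-3-[2,4-bis(methoxymethoxy)phenyl]prop-2-en-1-one | C=C(C)[C@H](CCC(C)(C)O[Si](CC)(CC)CC)Cc1c(OCOC)cc(OC)c(C(=O)C=C(N(CC)CC)c2ccc(OCOC)cc2OCOC)c1OCOC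
F8 | step 2 | 2-iodo-5-methoxybenzene-1,3-diol | COc1cc(O)c(I)c(O)c1
F9 | step 2 | 2-iodo-5-methoxy-1,3-bis(methoxymethoxy)benzene | COCOc1cc(OC)cc(OCOC)c1I
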